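## Structural features

Garcinisidone D is a depsidone: two benzene rings (ring A and ring B) are joined by a diaryl ether oxygen and by an aryl ester, which together close a central seven-membered dioxepinone. Each benzene ring is also fused to a 2,2-dimethyl-2H-pyran, so the molecule is best read as two 2H-chromenes; both are numbered O1, C2, C3=C4, C4a, C5–C8, C8a, with primes for ring B. Ring A is a fully substituted phloroglucinol: C5 carries the ether oxygen, C6 the lactone carbonyl carbon, C7 a hydroxyl hydrogen-bonded to that carbonyl, and C8 the prenyl group. Ring B is 1,2,4,5-tetraoxygenated: C5′ carries the ester oxygen, C6′ the ether oxygen, C7′ the only aromatic hydrogen and C8′ a free hydroxyl. There is no stereocentre, so the whole problem is one of regiochemistry. The fragile parts are: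
- the aryl ester, which is opened by bases and nucleophiles;
- the three electron-rich alkenes, which are sensitive to acid, electrophilic halogen and oxidants;
- the prenyl/C7–OH pair, which closes to a chroman in strong acid;
- ring B, which becomes an air-sensitive hydroquinone once the C5′ and C8′ oxygens are both free.

The real difficulty is to tell apart the three oxygens of ring A and the four of ring B, and to make a diaryl ether flanked on both sides next to a carboxyl group. The key step uses the fact that on ring A the ether oxygen (C5) and the carboxyl carbon (C6) sit on adjacent carbons with an oxygen on C7. That is exactly the pattern produced when a nucleophile and then an electrophile add across a 3-alkoxyaryne.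

## Logic of the disconnections

34 is opened at the ester C(=O)–O bond to ring B C5′, giving 33. This is the most labile bond of the target and is therefore made last. The cut turns the dioxepinone into an open diaryl ether acid. The forward ring closure needs the activated acid to be reached only by the C5′ hydroxyl, which geometry ensures, and high dilution.

33 is traced to 32 by putting methoxymethyl acetals back on the C7, C5′ and C8′ oxygens. These acetals survive alkyllithiums, hydride and fluoride, all of which the route uses, and come off with mild acid. The forward step must be mild enough for the prenyl group and both chromenes, and must exclude air.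

32 is cut at two adjacent bonds of ring A: C5–O (ether) and C6–CO2H. This gives 16, 28 and 29. The cut is made here because the two bonds are vicinal and the C7 oxygen fixes the direction of addition to the aryne. It divides the molecule into two chromenes of similar size, and ring A needs no carboxyl group beforehand. The forward step requires that 28 enters as its phenoxide without any proton source and that the aryne from 16 is released slowly under 29.

16 goes back to 14 (S–O bond) and 14 to 13 (carbamate C–O bond). 13 is cut at the C8–CH2 bond to give 10 and 11. 10 is cut at C6–Si to give 8, and 8 goes back to 7 by removing the carbamoyl group. The carbamate is both the mask for the oxygen that becomes the triflate and the director that places silicon on C6. Once C6 is blocked, C8 is the only ring C–H left for the prenyl group. The forward steps require low temperature, so that the carbamoyl group does not migrate, and a second metalation that goes to the ring C–H.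

7 is traced through 5 and 4 to 1 and 2. The C3=C4 alkene comes from a C4 ketone. The C7 acetal is put on while that ketone holds the C5 hydroxyl in a hydrogen bond. The chromanone comes from cutting C4–C4a and O1–C2. This is where the oxygens of ring A are told apart: the carbonyl makes one of the two remaining hydroxyls unreactive. The forward steps require reduction of a hydrogen-bonded ketone and a mild dehydration.

28 is cut at the C6′–O bond back to the bromide 25. The pyran ring of 25 is opened (C4′–C4a′ and then O1′–C2′) through 23 to 21 and 22. 21 comes from 18 by the same bromine-to-oxygen exchange, and 18 from 17. The two bromines of 17 are latent oxygens that are unmasked one at a time, so the four oxygens of ring B are distinguished without any selective protection. The forward steps require a clean single bromine–lithium exchange; the Claisen step has only one free ortho carbon to go to.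

## Other disconnections considered

Alternative 1: The cut removes three C–C bonds of ring A. One is the bond between the ether-bearing carbon and the carbonyl-bearing carbon. The other two flank the carbons that carry the prenyl group and the future pyran oxygen. In the forward direction a cationic monovalent rhodium bisphosphine catalyst would join the ring B diyne A1 (an aryl ethynyl ether and an ethoxypropiolate ester on neighbouring oxygens) with the siloxyalkyne A2. This [2+2+2] cycloaddition would give depsidone A3, closing ring A and the seven-membered ring together.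
- In its favour: a hexasubstituted benzene and the dioxepinone arise in one step from open-chain pieces, and the reaction class is well established. On precedent it is the better of the two plans. It also closes two rings, where the chosen key step closes none.
- Against it: the ethynyl ether and the alkoxypropiolate are sensitive to hydrolysis. The tether closes a seven-membered ring, which is slower than the usual five- or six-membered cases and leaves room for self-trimerisation of A2. The orientation of A2 decides whether the prenyl group ends up beside the ethoxy carbon or beside the C–H carbon, and only sterics bias it.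
- After A3 much remains: silyl removal, pyran annulation on ring A, cleavage of an ethyl ether with a boron trihalide in the presence of prenyl and chromene groups, and acetal removal.
- Comparison: Alternative 1 solves the substitution of ring A and the medium ring at once. The chosen plan brings both chromenes and the prenyl group through the coupling intact and needs only two steps afterwards. In step count the two are about equal before the key step, and the chosen plan is shorter after it.

Alternative 2: The cut removes, on each benzene ring, the aryl C4a–C4 bond and the O1–C2 bond of the pyran. In the forward direction two equivalents of 3-methylbut-2-enal A5 would condense with the two free phenols of the depsidone core A4 under amine catalysis (condensation, then oxa-6π electrocyclisation) to give A6.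
- In its favour: one simple reagent is used twice, and four bonds and two rings form in one operation. Regiochemistry is forced, because each reacting phenol has a single free ortho carbon and the C7 hydroxyl has none. The reaction type is known, so on precedent it is better than the chosen key step. Like the chosen plan, it raises no stereochemical question.
- Against it: the aryl ester of A4 must survive an amine at elevated temperature. The reacting carbon of ring B lies next to an acyloxy group and is deactivated, while the ring A phenol is para to the lactone carbonyl, so the two annulations would run at very different rates. A4 also carries a prenyl group beside a free phenol.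
- Comparison: A4 still contains the diaryl ether and the ester, so the hardest bond construction is only postponed. A coupling of the kind chosen here, or an Ullmann reaction, would still be needed to reach A4. The saving is at most one or two steps for the pyran rings, against a less certain final stage.

Alternative 3: The cut removes the C5′–C6′ bond of ring B. In the forward direction the 4-hydroxy-4-(2-aryloxyvinyl)cyclobutenone A7 would be heated. Its four-membered ring opens to a dienylketene, which closes between the ketene carbon and the aryloxy-bearing vinyl carbon and tautomerises to the hydroquinone A8.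
- In its favour: all four oxygens of ring B and the pyran fusion are fixed by construction from a squaric acid ester. The conditions are neutral and thermal, and the reaction type is known, which is again better than the chosen step on precedent. The position of the ether oxygen is as well defined as in the chosen plan.
- Against it: ring A must already carry its carboxyl group as an ester, and must be attached through an enol ether made from a hindered phenol. The product is a free, oxidisable hydroquinone with a saturated chroman, so a quinone-type dehydrogenation to the chromene would compete with oxidation of ring B. The hindered methyl ester must still be turned into the lactone.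
- Comparison: Alternative 3 solves ring B, which the chosen plan solves in five simple steps from a dibromohydroquinone. It does nothing for ring A or for the carboxyl group, and the bicyclic cyclobutenedione makes it clearly longer.

Key step: step 14

Remark on the chemistry: the substitution patterns of the two coupling partners were checked atom by atom against the target (ring A: C5 triflate, C6 silicon, C7 acetal, C8 prenyl; ring B: C5′ and C8′ acetals, C6′ hydroxyl) and need no correction. Three things are changed in how they are made and used:
- the ring A oxygens are told apart through a chromanone;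
- silicon is introduced by directed metalation;
- the ring B partner enters the coupling as its preformed potassium salt in THF.

## Route

Step 1
Reactants: 1 phloroglucinol; 2 3-methylbut-2-enoic acid
Product: 4 5,7-dihydroxy-2,2-dimethylchroman-4-one, via aryl enone 3 (not isolated)
Conditions: MeSO3H, P2O5, 70 °C
Reagents that add atoms: none
Why: Friedel–Crafts acylation of the symmetrical triol and oxa-Michael closure of an ortho hydroxyl onto the enone give the chromanone; all ring positions of 1 are equivalent, and the C4 carbonyl made here later distinguishes the C5 and C7 hydroxyls.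

Step 2
Reactants: 4 5,7-dihydroxy-2,2-dimethylchroman-4-one
Product: 5 5-hydroxy-7-(methoxymethoxy)-2,2-dimethylchroman-4-one
Conditions: MOMCl (1.1 equiv), K2CO3, acetone, 0 °C to rt
Reagents that add atoms: chloromethyl methyl ether, COCCl
Why: Williamson-type O-alkylation under chelation control; the C5 hydroxyl is held in a hydrogen bond to the C4 carbonyl and is much less nucleophilic, so only the C7 oxygen should be alkylated.

Step 3
Reactants: 5 5-hydroxy-7-(methoxymethoxy)-2,2-dimethylchroman-4-one
Product: 7 7-(methoxymethoxy)-2,2-dimethyl-2H-chromen-5-ol, via chromanol 6 (not isolated)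
Conditions: NaBH4, THF/EtOH, 0 °C to rt; then pyridinium p-toluenesulfonate (cat.), toluene, 60 °C
Reagents that add atoms: none
Why: Hydride reduction of the aryl ketone gives a benzylic alcohol that loses water easily through a cation stabilised by the ortho hydroxyl and the para acetal oxygen (reduction–dehydration route to 2H-chromenes); the C4 stereocentre of 6 is racemic and is erased.

Step 4
Reactants: 7 7-(methoxymethoxy)-2,2-dimethyl-2H-chromen-5-ol
Product: 8 7-(methoxymethoxy)-2,2-dimethyl-2H-chromen-5-yl N,N-diethylcarbamate
Conditions: NaH, Et2NCOCl, THF, 0 °C to rt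
Reagents that add atoms: N,N-diethylcarbamoyl chloride, CCN(CC)C(Cl)=O
Why: O-acylation of the sodium phenoxide; the carbamate masks the oxygen that will become the triflate and is the strongest director for the two metalations that follow.

Step 5
Reactants: 8 7-(methoxymethoxy)-2,2-dimethyl-2H-chromen-5-yl N,N-diethylcarbamate
Product: 10 7-(methoxymethoxy)-2,2-dimethyl-6-(trimethylsilyl)-2H-chromen-5-yl N,N-diethylcarbamate, via aryllithium 9 (not isolated)
Conditions: s-BuLi, TMEDA, THF, −78 °C; Me3SiCl, −78 °C to rt
Reagents that add atoms: chlorotrimethylsilane, C[Si](C)(C)Cl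
Why: Directed ortho-metalation; C6–H lies between the carbamate and the acetal, the two best directors, so lithiation should go there and not to C8, and at −78 °C the anionic ortho-Fries shift is slow enough for the silyl chloride to trap the anion.

Step 6
Reactants: 10 7-(methoxymethoxy)-2,2-dimethyl-6-(trimethylsilyl)-2H-chromen-5-yl N,N-diethylcarbamate; 11 1-bromo-3-methylbut-2-ene (prenyl bromide)
Product: 13 7-(methoxymethoxy)-2,2-dimethyl-8-(3-methylbut-2-enyl)-6-(trimethylsilyl)-2H-chromen-5-yl N,N-diethylcarbamate, via aryllithium 12 (not isolated)
Conditions: s-BuLi, TMEDA, THF, −78 °C; CuBr·SMe2 (10 mol%), then 11, −78 °C to rt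
Reagents that add atoms: none
Why: A second directed ortho-metalation at the only ring C–H left (C8, between the acetal oxygen and the pyran oxygen), then copper-catalysed SN2 allylation with the primary allylic bromide; silicon blocks C6, so no carbamoyl shift is possible.

Step 7
Reactants: 13 7-(methoxymethoxy)-2,2-dimethyl-8-(3-methylbut-2-enyl)-6-(trimethylsilyl)-2H-chromen-5-yl N,N-diethylcarbamate
Product: 14 7-(methoxymethoxy)-2,2-dimethyl-8-(3-methylbut-2-enyl)-6-(trimethylsilyl)-2H-chromen-5-ol
Conditions: LiAlH4, THF, 0 °C to reflux; then H2O, aq. NaOH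
Reagents that add atoms: none
Why: Reductive cleavage of the aryl carbamate (hydride adds to the carbonyl, the phenoxide leaves and the formamide is reduced further); the acetal, the aryl–silicon bond and both alkenes are inert to hydride.

Step 8
Reactants: 14 7-(methoxymethoxy)-2,2-dimethyl-8-(3-methylbut-2-enyl)-6-(trimethylsilyl)-2H-chromen-5-ol
Product: 16 7-(methoxymethoxy)-2,2-dimethyl-8-(3-methylbut-2-enyl)-6-(trimethylsilyl)-2H-chromen-5-yl trifluoromethanesulfonate, via lithium phenoxide 15 (not isolated)
Conditions: n-BuLi, Et2O, −78 °C; Tf2O, −78 to 0 °C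
Reagents that add atoms: trifluoromethanesulfonic anhydride, O=S(=O)(OS(=O)(=O)C(F)(F)F)C(F)(F)F
Why: O-sulfonylation of the hindered lithium phenoxide, the same trapping that ends retro-Brook routes to ortho-silyl aryl triflates; no acid or amine is present that could attack the acetal or the aryl–silicon bond.

Step 9
Reactants: 17 2,5-dibromobenzene-1,4-diol
Product: 18 1,4-dibromo-2,5-bis(methoxymethoxy)benzene
Conditions: NaH, MOMCl, DMF, 0 °C to rt
Reagents that add atoms: chloromethyl methyl ether, COCCl
Why: Double O-alkylation of the symmetrical hydroquinone; the two bromines are kept as latent oxygens.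

Step 10
Reactants: 18 1,4-dibromo-2,5-bis(methoxymethoxy)benzene
Product: 21 4-bromo-2,5-bis(methoxymethoxy)phenol, via aryllithium 19 (not isolated), via boronate 20 (not isolated)
Conditions: n-BuLi (1.05 equiv), THF, −78 °C; B(OMe)3; then H2O2, aq. NaOH, 0 °C
Reagents that add atoms: hydrogen peroxide, OO; trimethyl borate, COB(OC)OC (its atoms stay in 20 only)
Why: Bromine–lithium exchange should stop after one bromine because a second exchange would place two carbanions on one ring; borylation and the oxidative 1,2-shift of the aryl group from boron to oxygen then give the phenol.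

Step 11
Reactants: 21 4-bromo-2,5-bis(methoxymethoxy)phenol; 22 3-chloro-3-methylbut-1-yne
Product: 23 1-bromo-2,5-bis(methoxymethoxy)-4-[(2-methylbut-3-yn-2-yl)oxy]benzene
Conditions: K2CO3, KI (cat.), CuI (cat.), acetone, 55 °C
Reagents that add atoms: none
Why: Copper-assisted O-alkylation of the phenoxide with the tertiary propargylic chloride, the standard entry to aryl 1,1-dimethylpropargyl ethers.

Step 12
Reactants: 23 1-bromo-2,5-bis(methoxymethoxy)-4-[(2-methylbut-3-yn-2-yl)oxy]benzene
Product: 25 6-bromo-5,8-bis(methoxymethoxy)-2,2-dimethyl-2H-chromene, via allenyl phenol 24 (not isolated)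
Conditions: N,N-diethylaniline, 160 °C
Reagents that add atoms: none
Why: Aryl propargyl ether Claisen rearrangement to the only free ortho carbon, then a 1,5-hydrogen shift and oxa-6π electrocyclisation close the 2,2-dimethyl-2H-pyran; the other ortho carbon carries an acetal oxygen and is blocked.

Step 13
Reactants: 25 6-bromo-5,8-bis(methoxymethoxy)-2,2-dimethyl-2H-chromene
Product: 28 5,8-bis(methoxymethoxy)-2,2-dimethyl-2H-chromen-6-ol, via aryllithium 26 (not isolated), via boronate 27 (not isolated)
Conditions: n-BuLi, THF, −78 °C; B(OMe)3; then H2O2, aq. NaOH, 0 °C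
Reagents that add atoms: hydrogen peroxide, OO; trimethyl borate, COB(OC)OC (its atoms stay in 27 only)
Why: The second latent oxygen is unmasked by the same exchange–borylation–oxidation sequence; basic peroxide does not epoxidise the electron-rich chromene alkene.

Step 14
Reactants: 16 7-(methoxymethoxy)-2,2-dimethyl-8-(3-methylbut-2-enyl)-6-(trimethylsilyl)-2H-chromen-5-yl trifluoromethanesulfonate; 28 5,8-bis(methoxymethoxy)-2,2-dimethyl-2H-chromen-6-ol; 29 carbon dioxide
Product: 32 5-{[5,8-bis(methoxymethoxy)-2,2-dimethyl-2H-chromen-6-yl]oxy}-7-(methoxymethoxy)-2,2-dimethyl-8-(3-methylbut-2-enyl)-2H-chromene-6-carboxylic acid, via potassium phenoxide 30 (not isolated), via aryne 31 (not isolated)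
Conditions: 28 (1.5 equiv), KH, THF, 0 °C; then 16, KF, 18-crown-6, CO2 (1 atm), THF, 0 °C to rt; cold 0.5 M HCl to pH 3
Reagents that add atoms: none
Why: Proposed new method: fluoride attacks the silicon of 16 and triflate leaves from the neighbouring carbon to give aryne 31 (ring A C5≡C6); the phenoxide oxygen of 30 adds to C5 and the aryl anion left on C6 adds to CO2, so the C5–O ether bond and the C6–CO2 bond form in one flask. The closest known reactions are the three-component unions of arynes with amines or imines and CO2, where the nitrogen nucleophile is likewise held reversibly by CO2, and the fluoride-promoted O-arylation of phenols by arynes, where the same aryl anion is simply protonated; capture of a phenoxide adduct by CO2 has no precedent. No ring is closed and no stereocentre is formed. The selectivity needed is regiochemical: the C7 acetal oxygen polarises the aryne inductively, so the nucleophile should enter at the distal carbon C5 and the charge should develop on C6 beside that oxygen, where the acetal can also chelate the cation (the 3-alkoxyaryne rule). Carboxylation is favoured over protonation by using the preformed potassium salt 30 in THF, so that neither an O–H nor an acidic solvent C–H is present, and by releasing the aryne slowly under a CO2 atmosphere. The carbonate formed from 30 and CO2 is in equilibrium with free phenoxide and is the weaker nucleophile, so it should act only as a reservoir.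

Step 15
Reactants: 32 5-{[5,8-bis(methoxymethoxy)-2,2-dimethyl-2H-chromen-6-yl]oxy}-7-(methoxymethoxy)-2,2-dimethyl-8-(3-methylbut-2-enyl)-2H-chromene-6-carboxylic acid
Product: 33 5-[(5,8-dihydroxy-2,2-dimethyl-2H-chromen-6-yl)oxy]-7-hydroxy-2,2-dimethyl-8-(3-methylbut-2-enyl)-2H-chromene-6-carboxylic acid
Conditions: 3 M aq. HCl/THF (1:4), 40 °C, argon, degassed solvents
Reagents that add atoms: none
Why: Acid hydrolysis of the three aryl methoxymethyl acetals; the freed C7 hydroxyl is tied to the carboxyl group by a hydrogen bond, which should keep it from adding to the prenyl alkene, and air is excluded because ring B is now a hydroquinone.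

Step 16
Reactants: 33 5-[(5,8-dihydroxy-2,2-dimethyl-2H-chromen-6-yl)oxy]-7-hydroxy-2,2-dimethyl-8-(3-methylbut-2-enyl)-2H-chromene-6-carboxylic acid
Product: 34 garcinisidone D
Conditions: DCC, DMAP (cat.), CH2Cl2/THF (2 mM), 0 °C to rt, argon
Reagents that add atoms: none
Why: Carbodiimide lactonisation of the Steglich type; only the C5′ hydroxyl, ortho to the ether oxygen, can reach the activated acid (seven-membered ring), the C8′ and C7 hydroxyls cannot close any ring, and high dilution should suppress intermolecular esters.

## Compound list

1 | phloroglucinol (benzene-1,3,5-triol) | Oc1cc(O)cc(O)c1 | starting material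
2 | 3-methylbut-2-enoic acid | CC(C)=CC(=O)O | starting material
3 | 3-methyl-1-(2,4,6-trihydroxyphenyl)but-2-en-1-one | CC(C)=CC(=O)c1c(O)cc(O)cc1O | intermediate (not isolated)
4 | 5,7-dihydroxy-2,2-dimethylchroman-4-one | CC1(C)CC(=O)c2c(O)cc(O)cc2O1 | intermediate
5 | 5-hydroxy-7-(methoxymethoxy)-2,2-dimethylchroman-4-one | COCOc1cc(O)c2C(=O)CC(C)(C)Oc2c1 | intermediate
6 | 7-(methoxymethoxy)-2,2-dimethylchromane-4,5-diol (racemic at C4) | COCOc1cc(O)c2C(O)CC(C)(C)Oc2c1 | intermediate (not isolated)
7 | 7-(methoxymethoxy)-2,2-dimethyl-2H-chromen-5-ol | COCOc1cc(O)c2C=CC(C)(C)Oc2c1 | intermediate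
8 | 7-(methoxymethoxy)-2,2-dimethyl-2H-chromen-5-yl N,N-diethylcarbamate | CCN(CC)C(=O)Oc1cc(OCOC)cc2OC(C)(C)C=Cc12 | intermediate
9 | [5-(diethylcarbamoyloxy)-7-(methoxymethoxy)-2,2-dimethyl-2H-chromen-6-yl]lithium | CCN(CC)C(=O)Oc1c([Li])c(OCOC)cc2OC(C)(C)C=Cc12 | intermediate (not isolated)
10 | 7-(methoxymethoxy)-2,2-dimethyl-6-(trimethylsilyl)-2H-chromen-5-yl N,N-diethylcarbamate | CCN(CC)C(=O)Oc1c([Si](C)(C)C)c(OCOC)cc2OC(C)(C)C=Cc12 | intermediate
11 | 1-bromo-3-methylbut-2-ene (prenyl bromide) | CC(C)=CCBr | starting material
12 | [5-(diethylcarbamoyloxy)-7-(methoxymethoxy)-2,2-dimethyl-6-(trimethylsilyl)-2H-chromen-8-yl]lithium | CCN(CC)C(=O)Oc1c([Si](C)(C)C)c(OCOC)c([Li])c2OC(C)(C)C=Cc12 | intermediate (not isolated)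
13 | 7-(methoxymethoxy)-2,2-dimethyl-8-(3-methylbut-2-enyl)-6-(trimethylsilyl)-2H-chromen-5-yl N,N-diethylcarbamate | CCN(CC)C(=O)Oc1c([Si](C)(C)C)c(OCOC)c(CC=C(C)C)c2OC(C)(C)C=Cc12 | intermediate
14 | 7-(methoxymethoxy)-2,2-dimethyl-8-(3-methylbut-2-enyl)-6-(trimethylsilyl)-2H-chromen-5-ol | CC(C)=CCc1c(OCOC)c([Si](C)(C)C)c(O)c2C=CC(C)(C)Oc12 | intermediate
15 | lithium 7-(methoxymethoxy)-2,2-dimethyl-8-(3-methylbut-2-enyl)-6-(trimethylsilyl)-2H-chromen-5-olate | CC(C)=CCc1c(OCOC)c([Si](C)(C)C)c([O-])c2C=CC(C)(C)Oc12.[Li+] | intermediate (not isolated)
16 | 7-(methoxymethoxy)-2,2-dimethyl-8-(3-methylbut-2-enyl)-6-(trimethylsilyl)-2H-chromen-5-yl trifluoromethanesulfonate | CC(C)=CCc1c(OCOC)c([Si](C)(C)C)c(OS(=O)(=O)C(F)(F)F)c2C=CC(C)(C)Oc12 | intermediate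
17 | 2,5-dibromobenzene-1,4-diol | Oc1cc(Br)c(O)cc1Br | starting material
18 | 1,4-dibromo-2,5-bis(methoxymethoxy)benzene | COCOc1cc(Br)c(OCOC)cc1Br | intermediate
19 | [4-bromo-2,5-bis(methoxymethoxy)phenyl]lithium | COCOc1cc([Li])c(OCOC)cc1Br | intermediate (not isolated)
20 | dimethyl [4-bromo-2,5-bis(methoxymethoxy)phenyl]boronate | COCOc1cc(B(OC)OC)c(OCOC)cc1Br | intermediate (not isolated)
21 | 4-bromo-2,5-bis(methoxymethoxy)phenol | Oc1cc(OCOC)c(Br)cc1OCOC | intermediate
22 | 3-chloro-3-methylbut-1-yne | CC(C)(Cl)C#C | starting material
23 | 1-bromo-2,5-bis(methoxymethoxy)-4-[(2-methylbut-3-yn-2-yl)oxy]benzene | C#CC(C)(C)Oc1cc(OCOC)c(Br)cc1OCOC | intermediate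
24 | 4-bromo-3,6-bis(methoxymethoxy)-2-(3-methylbuta-1,2-dien-1-yl)phenol | CC(C)=C=Cc1c(O)c(OCOC)cc(Br)c1OCOC | intermediate (not isolated)
25 | 6-bromo-5,8-bis(methoxymethoxy)-2,2-dimethyl-2H-chromene | COCOc1cc(Br)c(OCOC)c2C=CC(C)(C)Oc12 | intermediate
26 | [5,8-bis(methoxymethoxy)-2,2-dimethyl-2H-chromen-6-yl]lithium | COCOc1cc([Li])c(OCOC)c2C=CC(C)(C)Oc12 | intermediate (not isolated)
27 | dimethyl [5,8-bis(methoxymethoxy)-2,2-dimethyl-2H-chromen-6-yl]boronate | COCOc1cc(B(OC)OC)c(OCOC)c2C=CC(C)(C)Oc12 | intermediate (not isolated)
28 | 5,8-bis(methoxymethoxy)-2,2-dimethyl-2H-chromen-6-ol | Oc1cc(OCOC)c2OC(C)(C)C=Cc2c1OCOC | intermediate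
29 | carbon dioxide | O=C=O | starting material
30 | potassium 5,8-bis(methoxymethoxy)-2,2-dimethyl-2H-chromen-6-olate | [K+].[O-]c1cc(OCOC)c2OC(C)(C)C=Cc2c1OCOC | intermediate (not isolated)
31 | 5,6-didehydro-7-(methoxymethoxy)-2,2-dimethyl-8-(3-methylbut-2-enyl)-2H-chromene (aryne) | CC(C)=CCC1=C(OCOC)C#CC2=C1OC(C)(C)C=C2 | intermediate (not isolated)
32 | 5-{[5,8-bis(methoxymethoxy)-2,2-dimethyl-2H-chromen-6-yl]oxy}-7-(methoxymethoxy)-2,2-dimethyl-8-(3-methylbut-2-enyl)-2H-chromene-6-carboxylic acid | OC(=O)c1c(OCOC)c(CC=C(C)C)c2OC(C)(C)C=Cc2c1Oc1cc(OCOC)c2OC(C)(C)C=Cc2c1OCOC | intermediate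
33 | 5-[(5,8-dihydroxy-2,2-dimethyl-2H-chromen-6-yl)oxy]-7-hydroxy-2,2-dimethyl-8-(3-methylbut-2-enyl)-2H-chromene-6-carboxylic acid | OC(=O)c1c(O)c(CC=C(C)C)c2OC(C)(C)C=Cc2c1Oc1cc(O)c2OC(C)(C)C=Cc2c1O | intermediate
34 | garcinisidone D | CC(C)=CCc1c(O)c2c(c3c1OC(C)(C)C=C3)Oc1cc(O)c3c(c1OC2=O)C=CC(C)(C)O3 | target

## Step count and least certain steps

Total: 16 steps. Longest linear sequence: 11 steps (steps 1–8 and 14–16); the ring B branch is 5 steps (9–13).

Step 14 (key step, proposed new method). Four things may go wrong:
- protonation of the aryl anion before it meets CO2, which would give the plain diaryl ether;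
- addition of the carbonate form of the phenoxide through oxygen, followed by acyl transfer, which would give an aryl ester instead of the ether acid;
- O-arylation of the product carboxylate by a second aryne;
- erosion of regiocontrol if steric pressure from the peri C4–H outweighs the inductive bias of the C7 acetal.

The fallback uses known chemistry. It sets out from 16 and 28 and comes back at 32. Free phenol 28 and 16 are treated with CsF in MeCN at rt without CO2. This is the established fluoride-promoted O-arylation of phenols by arynes, with the same regiochemistry and protonation on C6. It should give 5-{[5,8-bis(methoxymethoxy)-2,2-dimethyl-2H-chromen-6-yl]oxy}-7-(methoxymethoxy)-2,2-dimethyl-8-(3-methylbut-2-enyl)-2H-chromene F1. Ring A C6–H of F1 has two ortho oxygens and the para pyran oxygen and is the most electron-rich aromatic position. NBS in CH2Cl2 at −78 °C should therefore give the 6-bromo derivative of that diaryl ether F2. Bromine–lithium exchange with n-BuLi at −78 °C and a CO2 quench then give 32.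

Step 6. Four things may go wrong:
- metalation of a silicon-bound methyl group under the direction of the carbamate, in place of ring metalation at C8;
- metalation of the vinylic C4–H under the same direction;
- attack of the base on the carbamate carbonyl;
- allylation at the tertiary end of the allyl unit, giving the 1,1-dimethylallyl isomer.

The fallback abandons the carbamate for a silyl ether and a halogen and makes the aryl–silicon bond by a retro-Brook shift. It sets out from 7 and comes back at 15. Silylation of 7 (TIPSCl, imidazole, DMF) gives triisopropyl{[7-(methoxymethoxy)-2,2-dimethyl-2H-chromen-5-yl]oxy}silane F3. Lithiation of F3 with n-BuLi in THF at 0 °C should go to C8, between the acetal and the pyran oxygen, because the bulky silyl ether shields C6. CuBr·SMe2 and 11 then give triisopropyl{[7-(methoxymethoxy)-2,2-dimethyl-8-(3-methylbut-2-enyl)-2H-chromen-5-yl]oxy}silane F4. TBAF frees 7-(methoxymethoxy)-2,2-dimethyl-8-(3-methylbut-2-enyl)-2H-chromen-5-ol F5. NBS in CH2Cl2 at −78 °C brominates the only free ring position to give 6-bromo-7-(methoxymethoxy)-2,2-dimethyl-8-(3-methylbut-2-enyl)-2H-chromen-5-ol F6. HMDS in THF at reflux gives {[6-bromo-7-(methoxymethoxy)-2,2-dimethyl-8-(3-methylbut-2-enyl)-2H-chromen-5-yl]oxy}trimethylsilane F7. n-BuLi at −78 °C then causes bromine–lithium exchange and the 1,3 shift of silicon from oxygen to carbon, which gives 15. Triflation as in step 8 leads to 16.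

Step 15. Three things may go wrong:
- air oxidation of the freed ring B hydroquinone to a quinone during reaction or isolation;
- acid-promoted addition of the C7 hydroxyl to the prenyl alkene (chroman formation);
- hydration of a chromene alkene.

The fallback reverses the order of activation and unmasking, so the hydroquinone is consumed by ring closure and is never isolated. It sets out from 32 and comes back at 34. Compound 32 is converted with DCC and pentafluorophenol into the pentafluorophenyl ester of 32 F8. The same acid treatment then removes the acetals to give the pentafluorophenyl ester of 33 F9. Brief exposure to aq. NaHCO3 lets the C5′ hydroxyl attack the active ester and gives 34 directly, and no coupling agent ever meets the free phenols.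

Step 3. Three things may go wrong:
- incomplete reduction, because the hydrogen-bonded and partly deprotonated ketone is a poor electrophile;
- loss of the acetal during the acid dehydration;
- trapping of the benzylic cation by the alcohol solvent.

The fallback carbamoylates before reducing. It sets out from 5 and comes back at 8. NaH and Et2NCOCl convert 5 into 7-(methoxymethoxy)-2,2-dimethyl-4-oxochroman-5-yl N,N-diethylcarbamate F10, whose ketone is no longer chelated. NaBH4 gives 4-hydroxy-7-(methoxymethoxy)-2,2-dimethylchroman-5-yl N,N-diethylcarbamate F11 (racemic). Dehydration with pyridinium p-toluenesulfonate in toluene at 80 °C gives 8.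

## Further compounds

F1 | step 14 | 5-{[5,8-bis(methoxymethoxy)-2,2-dimethyl-2H-chromen-6-yl]oxy}-7-(methoxymethoxy)-2,2-dimethyl-8-(3-methylbut-2-enyl)-2H-chromene | CC(C)=CCc1c(OCOC)cc(Oc2cc(OCOC)c3OC(C)(C)C=Cc3c2OCOC)c2C=CC(C)(C)Oc12
F2 | step 14 | 6-bromo-5-{[5,8-bis(methoxymethoxy)-2,2-dimethyl-2H-chromen-6-yl]oxy}-7-(methoxymethoxy)-2,2-dimethyl-8-(3-methylbut-2-enyl)-2H-chromene | CC(C)=CCc1c(OCOC)c(Br)c(Oc2cc(OCOC)c3OC(C)(C)C=Cc3c2OCOC)c2C=CC(C)(C)Oc12
F3 | step 6 | triisopropyl{[7-(methoxymethoxy)-2,2-dimethyl-2H-chromen-5-yl]oxy}silane | CC(C)[Si](Oc1cc(OCOC)cc2OC(C)(C)C=Cc12)(C(C)C)C(C)C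
F4 | step 6 | triisopropyl{[7-(methoxymethoxy)-2,2-dimethyl-8-(3-methylbut-2-enyl)-2H-chromen-5-yl]oxy}silane | CC(C)=CCc1c(OCOC)cc(O[Si](C(C)C)(C(C)C)C(C)C)c2C=CC(C)(C)Oc12
F5 | step 6 | 7-(methoxymethoxy)-2,2-dimethyl-8-(3-methylbut-2-enyl)-2H-chromen-5-ol | CC(C)=CCc1c(OCOC)cc(O)c2C=CC(C)(C)Oc12
F6 | step 6 | 6-bromo-7-(methoxymethoxy)-2,2-dimethyl-8-(3-methylbut-2-enyl)-2H-chromen-5-ol | CC(C)=CCc1c(OCOC)c(Br)c(O)c2C=CC(C)(C)Oc12
F7 | step 6 | {[6-bromo-7-(methoxymethoxy)-2,2-dimethyl-8-(3-methylbut-2-enyl)-2H-chromen-5-yl]oxy}trimethylsilane | CC(C)=CCc1c(OCOC)c(Br)c(O[Si](C)(C)C)c2C=CC(C)(C)Oc12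
F8 | step 15 | pentafluorophenyl 5-{[5,8-bis(methoxymethoxy)-2,2-dimethyl-2H-chromen-6-yl]oxy}-7-(methoxymethoxy)-2,2-dimethyl-8-(3-methylbut-2-enyl)-2H-chromene-6-carboxylate | O=C(Oc1c(F)c(F)c(F)c(F)c1F)c1c(OCOC)c(CC=C(C)C)c2OC(C)(C)C=Cc2c1Oc1cc(OCOC)c2OC(C)(C)C=Cc2c1OCOC
F9 | step 15 | pentafluorophenyl 5-[(5,8-dihydroxy-2,2-dimethyl-2H-chromen-6-yl)oxy]-7-hydroxy-2,2-dimethyl-8-(3-methylbut-2-enyl)-2H-chromene-6-carboxylate | O=C(Oc1c(F)c(F)c(F)c(F)c1F)c1c(O)c(CC=C(C)C)c2OC(C)(C)C=Cc2c1Oc1cc(O)c2OC(C)(C)C=Cc2c1O
F10 | step 3 | 7-(methoxymethoxy)-2,2-dimethyl-4-oxochroman-5-yl N,N-diethylcarbamate | CCN(CC)C(=O)Oc1cc(OCOC)cc2OC(C)(C)CC(=O)c12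
F11 | step 3 | 4-hydroxy-7-(methoxymethoxy)-2,2-dimethylchroman-5-yl N,N-diethylcarbamate (racemic) | CCN(CC)C(=O)Oc1cc(OCOC)cc2OC(C)(C)CC(O)c12
A1 | alternative 1 | 6-(ethynyloxy)-8-(methoxymethoxy)-2,2-dimethyl-2H-chromen-5-yl 3-ethoxyprop-2-ynoate | C#COc1cc(OCOC)c2OC(C)(C)C=Cc2c1OC(=O)C#COCC
A2 | alternative 1 | triisopropyl[(5-methylhex-4-en-1-yn-1-yl)oxy]silane | CC(C)=CCC#CO[Si](C(C)C)(C(C)C)C(C)C
A3 | alternative 1 | depsidone with the ring B chromene and its methoxymethyl ether in place, ring A carrying prenyl, an ethyl ether beside the carbonyl and a triisopropylsilyl ether at the future pyran oxygen | CC(C)=CCc1c(OCC)c2c(cc1O[Si](C(C)C)(C(C)C)C(C)C)Oc1cc(OCOC)c3c(c1OC2=O)C=CC(C)(C)O3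
A4 | alternative 2 | 1,3,8-trihydroxy-7-(methoxymethoxy)-2-(3-methylbut-2-enyl)-11H-dibenzo[b,e][1,4]dioxepin-11-one | CC(C)=CCc1c(O)c2C(=O)Oc3cc(O)c(OCOC)cc3Oc2cc1O
A5 | alternative 2 | 3-methylbut-2-enal | CC(C)=CC=O
A6 | alternative 2 | garcinisidone D 8′-O-methoxymethyl ether | CC(C)=CCc1c(O)c2c(c3c1OC(C)(C)C=C3)Oc1cc(OCOC)c3c(c1OC2=O)C=CC(C)(C)O3
A7 | alternative 3 | methyl 5-{[2-(8-hydroxy-3,3-dimethyl-7-oxo-2-oxabicyclo[4.2.0]oct-1(6)-en-8-yl)ethenyl]oxy}-7-(methoxymethoxy)-2,2-dimethyl-8-(3-methylbut-2-enyl)-2H-chromene-6-carboxylate (racemic carbinol, alkene geometry not fixed) | COC(=O)c1c(OCOC)c(CC=C(C)C)c2OC(C)(C)C=Cc2c1OC=CC1(O)C(=O)C2=C1OC(C)(C)CC2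
A8 | alternative 3 | methyl 5-[(5,8-dihydroxy-2,2-dimethylchroman-6-yl)oxy]-7-(methoxymethoxy)-2,2-dimethyl-8-(3-methylbut-2-enyl)-2H-chromene-6-carboxylate | Oc1cc(Oc2c(C(=O)OC)c(OCOC)c(CC=C(C)C)c3OC(C)(C)C=Cc23)c(O)c2CCC(C)(C)Oc12
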